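The route rests on cutting two bonds that lie away from every stereocentre. One is C4–C5 of the piperidine (N1, C2 methyl, C3 ferulate oxygen, C6 chain), the one ring bond whose carbons are neither stereogenic nor bonded to N or O. The other is C9′–C10′, next to the C11′ ketone of the C1′–C12′ chain. Both are made as alkenes in one tandem ring-closing/cross metathesis of an acyclic secondary amine, protonated in the flask, with methyl vinyl ketone. The precursor carries C2, C3 and C6 preset: a TBS-protected anti amino alcohol from L-alanine, N-linked by iridium-catalysed allylic amination to a trideca-1,12-dien-3-yl unit. Hydrogenation, N-protection, esterification and acid deprotection finish the target.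

Key step: step 8

Remarks on the chemistry:
- Numbering used throughout: ring N1, C2 (methyl), C3 (oxygen), C4, C5, C6 (side chain); chain C1′–C12′ counted from the ring.
- L is O,O′-[(Ra)-1,1′-binaphthalene-2,2′-diyl] N,N-bis[(R)-1-phenylethyl]phosphoramidite.
- Assumption: the sense of induction of L (6S for an alkyl-substituted allyl unit) is assigned by analogy with aminations of linear alkyl-substituted allylic carbonates. If a test reaction showed the 6-epimer, the enantiomeric ligand would be used with no other change.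

Step 1
Reactants: 1 tert-butyl N-[(2S)-1-[methoxy(methyl)amino]-1-oxopropan-2-yl]carbamate (N-Boc-L-alanine N-methoxy-N-methylamide, commercial)
Product: 2 tert-butyl N-[(2S)-3-oxopent-4-en-2-yl]carbamate
Conditions: CH2=CHMgBr (3 equiv), THF, 0 °C; inverse quench into cold 1 M HCl
Reagents that add atoms: vinylmagnesium bromide, C=C[Mg]Br
Why: Weinreb ketone synthesis, in which one equivalent of Grignard reagent deprotonates the carbamate N–H (shielding C2 from enolisation) and the next adds to give a magnesium chelate that collapses to the enone only on the acidic inverse quench, which also keeps the released MeNHOMe protonated so that it cannot add to the vinyl ketone.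

Step 2
Reactants: 2 tert-butyl N-[(2S)-3-oxopent-4-en-2-yl]carbamate
Product: 3 tert-butyl N-[(2S,3R)-3-hydroxypent-4-en-2-yl]carbamate
Conditions: LiAlH(OtBu)3 (2.5 equiv), EtOH, −78 °C; aq. potassium sodium tartrate
Reagents that add atoms: none
Why: Chelation-controlled (Cram cyclic model) 1,2-reduction of an N-carbamoyl α-amino enone, in which the bulky hydride should attack the carbonyl held by the carbamate from the face away from the C2 methyl group and so set C3 as R (anti amino alcohol).

Step 3
Reactants: 3 tert-butyl N-[(2S,3R)-3-hydroxypent-4-en-2-yl]carbamate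
Product: 6 (2S,3R)-3-[tert-butyl(dimethyl)silyl]oxypent-4-en-2-amine, via silyl ether carbamate 4 (not isolated), via silyl carbamate 5 (not isolated)
Conditions: TBSOTf (2.5 equiv), 2,6-lutidine (4 equiv), CH2Cl2, 0 °C → rt; then K2CO3, MeOH/H2O, rt
Reagents that add atoms: tert-butyldimethylsilyl trifluoromethanesulfonate, CC(C)(C)[Si](C)(C)OS(=O)(=O)C(F)(F)F
Why: Silyl triflate/lutidine first silylates the alcohol and then exchanges the tert-butyl carbamate for a silyl carbamate with loss of isobutene; carbonate methanolysis of that labile Si–O bond and decarboxylation should free the primary amine while the secondary TBS ether and both stereocentres stay untouched.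

Step 4
Reactants: 7 undec-10-enal
Product: 8 ethyl (2E)-trideca-2,12-dienoate
Conditions: (EtO)2P(O)CH2CO2Et, NaH, THF, 0 °C → rt
Reagents that add atoms: triethyl phosphonoacetate, CCOC(=O)CP(=O)(OCC)OCC
Why: Horner–Wadsworth–Emmons olefination of an unhindered aldehyde with a stabilised phosphonate anion, which should give the E-enoate and leave the remote terminal alkene alone.

Step 5
Reactants: 8 ethyl (2E)-trideca-2,12-dienoate
Product: 9 (2E)-trideca-2,12-dien-1-ol
Conditions: iBu2AlH (2.2 equiv), CH2Cl2, −78 → 0 °C; aq. potassium sodium tartrate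
Reagents that add atoms: none
Why: 1,2-Reduction of an enoate to the allylic alcohol by an electrophilic aluminium hydride, which does not reduce either C=C bond.

Step 6
Reactants: 9 (2E)-trideca-2,12-dien-1-ol
Product: 10 methyl (2E)-trideca-2,12-dien-1-yl carbonate
Conditions: ClCO2Me, pyridine, CH2Cl2, 0 °C
Reagents that add atoms: methyl chloroformate, COC(=O)Cl
Why: Acylation of a primary alcohol by a chloroformate gives the linear allylic carbonate, the standard leaving group for iridium-catalysed allylic substitution.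

Step 7
Reactants: 6 (2S,3R)-3-[tert-butyl(dimethyl)silyl]oxypent-4-en-2-amine; 10 methyl (2E)-trideca-2,12-dien-1-yl carbonate
Product: 11 (3S)-N-[(2S,3R)-3-(tert-butyldimethylsilyloxy)pent-4-en-2-yl]trideca-1,12-dien-3-amine
Conditions: [Ir(cod)Cl]2 (2 mol %), L (4 mol %), TBD (8 mol %), THF, rt → 50 °C
Reagents that add atoms: none
Why: Iridium-catalysed asymmetric allylic amination, in which the catalyst formed from [Ir(cod)Cl]2, L and base ionises the carbonate (loss of CO2 and methanol) and the primary amine attacks the substituted allyl terminus to give the branched amine; the new stereocentre C6 (S) is set by the ligand (reagent control), and the hindered secondary amine should not react a second time.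

Step 8
Reactants: 11 (3S)-N-[(2S,3R)-3-(tert-butyldimethylsilyloxy)pent-4-en-2-yl]trideca-1,12-dien-3-amine; 12 methyl vinyl ketone
Product: 15 (3E)-12-[(2S,3R,6S)-3-(tert-butyldimethylsilyloxy)-2-methyl-1,2,3,6-tetrahydropyridin-6-yl]dodec-3-en-2-one, via triene ammonium tosylate 13 (not isolated), via tetrahydropyridinium tosylate 14 (not isolated)
Conditions: TsOH·H2O (1.0 equiv), CH2Cl2, rt; 12 (5 equiv), second-generation Hoveyda–Grubbs catalyst (5 mol %), CH2Cl2 (0.02 M), 40 °C, argon sweep; evaporate excess 12; aq. NaHCO3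
Reagents that add atoms: none
Why: Both events are olefin metatheses through ruthenacyclobutanes ([2+2] cycloaddition and cycloreversion), the closest known reactions being ring-closing metathesis of diallylic ammonium salts to 1,2,3,6-tetrahydropyridines and cross metathesis of terminal alkenes with enones. The six-membered ring is closed by ring-closing metathesis of the 1,7-diene formed by the vinyl groups on C3 and C6, which makes C4=C5 as a cis ring alkene and expels ethene. Cross metathesis of the unhindered chain terminus with excess 12 makes the C9′=C10′ enone, E under thermodynamic control, and expels a second ethene. No stereocentre is formed, and C2, C3 and C6 are sp3 carbons that the catalyst does not touch. The step needs site selectivity and a catalyst free of amine coordination: the two allylic vinyl groups are α-branched and flanked by the ammonium ion or the bulky silyl ether, so they are poor cross partners yet close enough to cyclise, and one equivalent of TsOH removes the nitrogen lone pair without leaving free acid to attack the silyl ether. Excess 12 is stripped before the basic work-up so that the liberated amine meets no Michael acceptor.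

Step 9
Reactants: 15 (3E)-12-[(2S,3R,6S)-3-(tert-butyldimethylsilyloxy)-2-methyl-1,2,3,6-tetrahydropyridin-6-yl]dodec-3-en-2-one
Product: 16 12-[(2S,3R,6S)-3-(tert-butyldimethylsilyloxy)-2-methylpiperidin-6-yl]dodecan-2-one
Conditions: H2 (1 atm), PtO2 (5 mol %), EtOAc, rt, stopped when 15 is consumed
Reagents that add atoms: none
Why: Heterogeneous hydrogenation over PtO2 in a neutral aprotic solvent should saturate the ring alkene and the enone C=C faster than it reduces a dialkyl ketone and with little allylic C–N or C–O hydrogenolysis; no stereocentre is made or disturbed.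

Step 10
Reactants: 16 12-[(2S,3R,6S)-3-(tert-butyldimethylsilyloxy)-2-methylpiperidin-6-yl]dodecan-2-one
Product: 17 tert-butyl (2S,3R,6S)-3-(tert-butyldimethylsilyloxy)-2-methyl-6-(11-oxododecyl)piperidine-1-carboxylate
Conditions: Boc2O (3 equiv), Et3N, THF, 50 °C
Reagents that add atoms: di-tert-butyl dicarbonate, CC(C)(C)OC(=O)OC(=O)OC(C)(C)C
Why: Carbamate formation at the only N–H in the molecule; the nitrogen is doubly α-branched, so excess reagent and gentle heating are planned, and ketone and silyl ether are inert.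

Step 11
Reactants: 17 tert-butyl (2S,3R,6S)-3-(tert-butyldimethylsilyloxy)-2-methyl-6-(11-oxododecyl)piperidine-1-carboxylate
Product: 18 tert-butyl (2S,3R,6S)-3-hydroxy-2-methyl-6-(11-oxododecyl)piperidine-1-carboxylate
Conditions: Bu4NF (1.5 equiv), THF, 0 °C → rt
Reagents that add atoms: none
Why: Fluoride-driven desilylation (strong Si–F bond) frees the C3 alcohol; attack of the alkoxide on the carbamate would need a bridged bicyclic carbamate and should not compete.

Step 12
Reactants: 19 ferulic acid
Product: 21 (E)-3-[3-methoxy-4-(methoxymethoxy)phenyl]prop-2-enoic acid, via methoxymethyl ester 20 (not isolated)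
Conditions: MOMCl (2.5 equiv), iPr2NEt (3 equiv), CH2Cl2, 0 °C → rt; then LiOH, THF/MeOH/H2O, rt; 1 M HCl to pH 4, 0 °C
Reagents that add atoms: chloromethyl methyl ether, COCCl; lithium hydroxide, [Li+].[OH-]
Why: O-Alkylation of phenoxide and carboxylate by the chloromethyl ether followed by saponification, which cleaves only the acetal ester and leaves the base-stable aryl MOM ether.

Step 13
Reactants: 18 tert-butyl (2S,3R,6S)-3-hydroxy-2-methyl-6-(11-oxododecyl)piperidine-1-carboxylate; 21 (E)-3-[3-methoxy-4-(methoxymethoxy)phenyl]prop-2-enoic acid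
Product: 22 tert-butyl (2S,3R,6S)-3-[(E)-3-[3-methoxy-4-(methoxymethoxy)phenyl]prop-2-enoyl]oxy-2-methyl-6-(11-oxododecyl)piperidine-1-carboxylate
Conditions: DCC (1.3 equiv), DMAP (0.3 equiv), CH2Cl2, 0 °C → rt
Reagents that add atoms: none
Why: Steglich esterification through the O-acylisourea and acylpyridinium ion acylates the only free hydroxyl; the C3–O bond is not broken, so the configuration is retained.

Step 14
Reactants: 22 tert-butyl (2S,3R,6S)-3-[(E)-3-[3-methoxy-4-(methoxymethoxy)phenyl]prop-2-enoyl]oxy-2-methyl-6-(11-oxododecyl)piperidine-1-carboxylate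
Product: 23 (2S,3R,6S)-2-methyl-6-(11-oxododecyl)piperidin-3-yl (E)-3-(4-hydroxy-3-methoxyphenyl)prop-2-enoate (target)
Conditions: CF3CO2H/CH2Cl2/H2O (20:78:2), 0 °C → rt; evaporate; aq. NaHCO3
Reagents that add atoms: none
Why: Acidolysis removes the Boc group (tert-butyl cation, then decarboxylation) and the aryl MOM acetal (oxocarbenium ion) in one operation, while the cinnamate ester and the ketone are stable to acid and the nitrogen stays protonated until the volatile by-products have been evaporated.

Compound list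
1 | tert-butyl N-[(2S)-1-[methoxy(methyl)amino]-1-oxopropan-2-yl]carbamate | C[C@H](NC(=O)OC(C)(C)C)C(=O)N(C)OC | starting material
2 | tert-butyl N-[(2S)-3-oxopent-4-en-2-yl]carbamate | O=C(C=C)[C@H](C)NC(=O)OC(C)(C)C | intermediate
3 | tert-butyl N-[(2S,3R)-3-hydroxypent-4-en-2-yl]carbamate | O[C@H](C=C)[C@H](C)NC(=O)OC(C)(C)C | intermediate
4 | tert-butyl N-[(2S,3R)-3-[tert-butyl(dimethyl)silyl]oxypent-4-en-2-yl]carbamate | CC(C)(C)[Si](C)(C)O[C@H](C=C)[C@H](C)NC(=O)OC(C)(C)C | intermediate
5 | tert-butyl(dimethyl)silyl N-[(2S,3R)-3-[tert-butyl(dimethyl)silyl]oxypent-4-en-2-yl]carbamate | CC(C)(C)[Si](C)(C)O[C@H](C=C)[C@H](C)NC(=O)O[Si](C)(C)C(C)(C)C | intermediate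
6 | (2S,3R)-3-[tert-butyl(dimethyl)silyl]oxypent-4-en-2-amine | CC(C)(C)[Si](C)(C)O[C@H](C=C)[C@H](C)N | intermediate
7 | undec-10-enal | C=CCCCCCCCCC=O | starting material
8 | ethyl (2E)-trideca-2,12-dienoate | C=CCCCCCCCC/C=C/C(=O)OCC | intermediate
9 | (2E)-trideca-2,12-dien-1-ol | C=CCCCCCCCC/C=C/CO | intermediate
10 | methyl (2E)-trideca-2,12-dien-1-yl carbonate | C=CCCCCCCCC/C=C/COC(=O)OC | intermediate
11 | (3S)-N-[(2S,3R)-3-(tert-butyldimethylsilyloxy)pent-4-en-2-yl]trideca-1,12-dien-3-amine | CC(C)(C)[Si](C)(C)O[C@H](C=C)[C@H](C)N[C@H](C=C)CCCCCCCCC=C | intermediate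
12 | methyl vinyl ketone (but-3-en-2-one) | CC(=O)C=C | starting material
13 | (3S)-N-[(2S,3R)-3-(tert-butyldimethylsilyloxy)pent-4-en-2-yl]trideca-1,12-dien-3-aminium 4-methylbenzenesulfonate | CC(C)(C)[Si](C)(C)O[C@H](C=C)[C@H](C)[NH2+][C@H](C=C)CCCCCCCCC=C.Cc1ccc(cc1)S(=O)(=O)[O-] | intermediate
14 | (2S,3R,6S)-3-(tert-butyldimethylsilyloxy)-2-methyl-6-[(9E)-11-oxododec-9-en-1-yl]-1,2,3,6-tetrahydropyridinium 4-methylbenzenesulfonate | CC(C)(C)[Si](C)(C)O[C@@H]1C=C[C@H](CCCCCCCC/C=C/C(C)=O)[NH2+][C@H]1C.Cc1ccc(cc1)S(=O)(=O)[O-] | intermediate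
15 | (3E)-12-[(2S,3R,6S)-3-(tert-butyldimethylsilyloxy)-2-methyl-1,2,3,6-tetrahydropyridin-6-yl]dodec-3-en-2-one | CC(C)(C)[Si](C)(C)O[C@@H]1C=C[C@H](CCCCCCCC/C=C/C(C)=O)N[C@H]1C | intermediate
16 | 12-[(2S,3R,6S)-3-(tert-butyldimethylsilyloxy)-2-methylpiperidin-6-yl]dodecan-2-one | CC(C)(C)[Si](C)(C)O[C@@H]1CC[C@H](CCCCCCCCCCC(C)=O)N[C@H]1C | intermediate
17 | tert-butyl (2S,3R,6S)-3-(tert-butyldimethylsilyloxy)-2-methyl-6-(11-oxododecyl)piperidine-1-carboxylate | CC(C)(C)[Si](C)(C)O[C@@H]1CC[C@H](CCCCCCCCCCC(C)=O)N(C(=O)OC(C)(C)C)[C@H]1C | intermediate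
18 | tert-butyl (2S,3R,6S)-3-hydroxy-2-methyl-6-(11-oxododecyl)piperidine-1-carboxylate | O[C@@H]1CC[C@H](CCCCCCCCCCC(C)=O)N(C(=O)OC(C)(C)C)[C@H]1C | intermediate
19 | ferulic acid | COc1cc(/C=C/C(=O)O)ccc1O | starting material
20 | methoxymethyl (E)-3-[3-methoxy-4-(methoxymethoxy)phenyl]prop-2-enoate | COCOC(=O)/C=C/c1ccc(OCOC)c(OC)c1 | intermediate
21 | (E)-3-[3-methoxy-4-(methoxymethoxy)phenyl]prop-2-enoic acid | COCOc1ccc(/C=C/C(=O)O)cc1OC | intermediate
22 | tert-butyl (2S,3R,6S)-3-[(E)-3-[3-methoxy-4-(methoxymethoxy)phenyl]prop-2-enoyl]oxy-2-methyl-6-(11-oxododecyl)piperidine-1-carboxylate | COCOc1ccc(/C=C/C(=O)O[C@@H]2CC[C@H](CCCCCCCCCCC(C)=O)N(C(=O)OC(C)(C)C)[C@H]2C)cc1OC | intermediate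
23 | (2S,3R,6S)-2-methyl-6-(11-oxododecyl)piperidin-3-yl (E)-3-(4-hydroxy-3-methoxyphenyl)prop-2-enoate | COc1cc(/C=C/C(=O)O[C@@H]2CC[C@H](CCCCCCCCCCC(C)=O)N[C@H]2C)ccc1O | target

Total step count: 14.
Longest linear sequence: 10 steps (1 → 23 through steps 1, 2, 3, 7, 8, 9, 10, 11, 13 and 14; the branch from 7 through steps 4, 5 and 6 is equally long).

Steps most likely to fail

1. Step 8. The enone may engage one of the allylic vinyl groups before the ring closes, the chain terminus may self-couple and leave dimeric material, or traces of unprotonated amine may stop the catalyst. The fallback sets out from 11, separates the two metatheses and moves the cross metathesis onto a carbamate. Ring-closing metathesis of the tosylate salt of 11 alone (same catalyst, no enone, 0.01 M CH2Cl2, 40 °C, then aq. NaHCO3) should give (2S,3R,6S)-3-(tert-butyldimethylsilyloxy)-6-(dec-9-en-1-yl)-2-methyl-1,2,3,6-tetrahydropyridine F1. Boc2O with Et3N in warm THF should convert it into tert-butyl (2S,3R,6S)-3-(tert-butyldimethylsilyloxy)-6-(dec-9-en-1-yl)-2-methyl-3,6-dihydro-2H-pyridine-1-carboxylate F2. Its unstrained ring alkene is no cross partner, so cross metathesis with 12 at higher concentration should give tert-butyl (2S,3R,6S)-3-(tert-butyldimethylsilyloxy)-2-methyl-6-[(9E)-11-oxododec-9-en-1-yl]-3,6-dihydro-2H-pyridine-1-carboxylate F3. Hydrogenation over PtO2 then comes back to the route at 17.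

2. Step 7. The branched-to-linear ratio may be poor, the chiral amine and the ligand may be a mismatched pair that erodes control at C6, or the α-branched amine may attack too slowly. The fallback sets out from 6 and 7 and forms the C6–vinyl bond instead of the C6–N bond. Condensation (MgSO4, CH2Cl2) should give (E)-N-[(2S,3R)-3-(tert-butyldimethylsilyloxy)pent-4-en-2-yl]undec-10-en-1-imine F4. Addition of CH2=CHMgBr premixed with CeCl3 (THF, −78 °C, to suppress α-deprotonation) should then give 11, where the fallback comes back to the route. Allylic 1,3-strain should hold C2–H in the imine plane, so attack anti to the silyloxy-bearing branch is expected to favour 6S. Selectivity is expected to be lower than with the catalyst, and the diastereomeric amines would be separated by chromatography. Steps 4 to 6 are then not needed.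

3. Step 10. Carbamate formation may stall at the doubly α-branched nitrogen next to the silyloxy-bearing carbon. The fallback sets out from 16 and uses a more reactive chloroformate with an orthogonal removal. Allyl chloroformate (CH2Cl2/aq. NaHCO3) should give prop-2-en-1-yl (2S,3R,6S)-3-(tert-butyldimethylsilyloxy)-2-methyl-6-(11-oxododecyl)piperidine-1-carboxylate F5. Bu4NF should give prop-2-en-1-yl (2S,3R,6S)-3-hydroxy-2-methyl-6-(11-oxododecyl)piperidine-1-carboxylate F6. DCC/DMAP esterification with 21 should give prop-2-en-1-yl (2S,3R,6S)-3-[(E)-3-[3-methoxy-4-(methoxymethoxy)phenyl]prop-2-enoyl]oxy-2-methyl-6-(11-oxododecyl)piperidine-1-carboxylate F7. Pd(PPh3)4 with morpholine (THF, rt) should remove the allyl carbamate and give (2S,3R,6S)-2-methyl-6-(11-oxododecyl)piperidin-3-yl (E)-3-[3-methoxy-4-(methoxymethoxy)phenyl]prop-2-enoate F8. CF3CO2H/CH2Cl2/H2O then cleaves the MOM ether and comes back to the route at 23.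

Further compounds
F1 | step 8 | (2S,3R,6S)-3-(tert-butyldimethylsilyloxy)-6-(dec-9-en-1-yl)-2-methyl-1,2,3,6-tetrahydropyridine | CC(C)(C)[Si](C)(C)O[C@@H]1C=C[C@H](CCCCCCCCC=C)N[C@H]1C
F2 | step 8 | tert-butyl (2S,3R,6S)-3-(tert-butyldimethylsilyloxy)-6-(dec-9-en-1-yl)-2-methyl-3,6-dihydro-2H-pyridine-1-carboxylate | CC(C)(C)[Si](C)(C)O[C@@H]1C=C[C@H](CCCCCCCCC=C)N(C(=O)OC(C)(C)C)[C@H]1C
F3 | step 8 | tert-butyl (2S,3R,6S)-3-(tert-butyldimethylsilyloxy)-2-methyl-6-[(9E)-11-oxododec-9-en-1-yl]-3,6-dihydro-2H-pyridine-1-carboxylate | CC(C)(C)[Si](C)(C)O[C@@H]1C=C[C@H](CCCCCCCC/C=C/C(C)=O)N(C(=O)OC(C)(C)C)[C@H]1C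
F4 | step 7 | (E)-N-[(2S,3R)-3-(tert-butyldimethylsilyloxy)pent-4-en-2-yl]undec-10-en-1-imine | CC(C)(C)[Si](C)(C)O[C@H](C=C)[C@H](C)/N=C/CCCCCCCCC=C
F5 | step 10 | prop-2-en-1-yl (2S,3R,6S)-3-(tert-butyldimethylsilyloxy)-2-methyl-6-(11-oxododecyl)piperidine-1-carboxylate | CC(C)(C)[Si](C)(C)O[C@@H]1CC[C@H](CCCCCCCCCCC(C)=O)N(C(=O)OCC=C)[C@H]1C
F6 | step 10 | prop-2-en-1-yl (2S,3R,6S)-3-hydroxy-2-methyl-6-(11-oxododecyl)piperidine-1-carboxylate | O[C@@H]1CC[C@H](CCCCCCCCCCC(C)=O)N(C(=O)OCC=C)[C@H]1C
F7 | step 10 | prop-2-en-1-yl (2S,3R,6S)-3-[(E)-3-[3-methoxy-4-(methoxymethoxy)phenyl]prop-2-enoyl]oxy-2-methyl-6-(11-oxododecyl)piperidine-1-carboxylate | COCOc1ccc(/C=C/C(=O)O[C@@H]2CC[C@H](CCCCCCCCCCC(C)=O)N(C(=O)OCC=C)[C@H]2C)cc1OC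
F8 | step 10 | (2S,3R,6S)-2-methyl-6-(11-oxododecyl)piperidin-3-yl (E)-3-[3-methoxy-4-(methoxymethoxy)phenyl]prop-2-enoate | COCOc1ccc(/C=C/C(=O)O[C@@H]2CC[C@H](CCCCCCCCCCC(C)=O)N[C@H]2C)cc1OC
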